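**Retrosynthetic overview**
1. Target 8 is genistein joined through C3' of its ring B to C8 of apigenin; the last operation is cleavage of three methyl ethers from 7.
2. The pyranone ring C of the isoflavone is opened at C4–C4a and at C2: Friedel–Crafts acylation of phloroglucinol 4 by arylacetic acid 3, then one-carbon ring closure with DMF.
3. Key disconnection: the biaryl bond C3'–C8, whose two carbons are both innately nucleophilic. Phenol 1 is oxidised to a phenoxonium-type species (an arylogous enolonium equivalent, electrophilic at its ortho carbon), and C8 of apigenin trimethyl ether 2 attacks it.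
4. Ring order: the flavone rings and the phloroglucinol ring are bought intact; the biaryl bond is made first and the isoflavone pyranone ring second.

Assumption: the target has no stereocentre and no defined axial configuration (the biaryl axis is taken as freely rotating), so no stereocontrol is needed; apigenin trimethyl ether is taken as a purchasable starting material.

**Step 1**
Reactants: 1 4-hydroxyphenylacetic acid; 2 5,7-dimethoxy-2-(4-methoxyphenyl)-4H-chromen-4-one (apigenin trimethyl ether)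
Product: 3 2-{4-hydroxy-3-[5,7-dimethoxy-2-(4-methoxyphenyl)-4-oxo-4H-chromen-8-yl]phenyl}acetic acid
Conditions: FeCl3 (10 mol %), t-BuOOt-Bu (1.5 equiv), HFIP, rt; 2 in twofold excess; then NaHCO3 extraction
Reagents that add atoms: none
Why: Proposed new method: FeCl3/t-BuOOt-Bu in HFIP oxidises the phenol of 1 (an enol) at iron to a phenoxyl/phenoxonium species, an arylogous enolonium equivalent whose ortho carbon is now electrophilic (the para position is blocked by the CH2CO2H group), and the most electron-rich C–H of 2, C8 (ortho, ortho and para to three oxygen donors, and the site at which 5,7-dimethoxyflavones are halogenated), attacks it, after which loss of a second electron and of H+ rearomatises both rings; the closest known reaction type is the iron-catalysed oxidative cross-coupling of para-substituted, tyrosine-type phenols with polymethoxyarenes in HFIP, extended here to ring A of a flavone as the arene partner.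

**Step 2**
Reactants: 3 2-{4-hydroxy-3-[5,7-dimethoxy-2-(4-methoxyphenyl)-4-oxo-4H-chromen-8-yl]phenyl}acetic acid; 4 phloroglucinol (benzene-1,3,5-triol)
Product: 7 8-[5-(5,7-dihydroxy-4-oxo-4H-chromen-3-yl)-2-hydroxyphenyl]-5,7-dimethoxy-2-(4-methoxyphenyl)-4H-chromen-4-one, via deoxybenzoin 5 (not isolated), via enaminone 6 (not isolated)
Conditions: BF3·Et2O (solvent), 85 °C; then DMF, MsCl, 70 °C; aq. work-up
Reagents that add atoms: N,N-dimethylformamide (DMF), CN(C)C=O
Why: BF3 activates the acid for Friedel–Crafts acylation of the highly nucleophilic, symmetric phloroglucinol (only one regioisomer is possible, and the deactivated flavone ring A does not compete), and the deoxybenzoin is then aminomethylenated at its active CH2 by the DMF/MsCl iminium reagent and closes through an ortho OH with loss of Me2NH, which is the one-pot deoxybenzoin isoflavone synthesis used for genistein and tolerates free phenols.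

**Step 3**
Reactants: 7 8-[5-(5,7-dihydroxy-4-oxo-4H-chromen-3-yl)-2-hydroxyphenyl]-5,7-dimethoxy-2-(4-methoxyphenyl)-4H-chromen-4-one
Product: 8 8-[5-(5,7-dihydroxy-4-oxo-4H-chromen-3-yl)-2-hydroxyphenyl]-5,7-dihydroxy-2-(4-hydroxyphenyl)-4H-chromen-4-one (CNP0142623.0)
Conditions: BBr3 (15 equiv), CH2Cl2, −78 °C to rt; then MeOH, H2O
Reagents that add atoms: none
Why: BBr3 cleaves all three aryl methyl ethers (Lewis acid–base complexation, then SN2 attack of bromide on methyl) at or below room temperature, where neither pyranone ring opens and the acid-promoted Wessely–Moser isomerisation of the 8-aryl flavone to its 6-aryl isomer does not set in, so the biaryl bond and both heterocycles survive.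

**Compound list**
1 | 4-hydroxyphenylacetic acid | OC(=O)Cc1ccc(O)cc1 | starting material
2 | 5,7-dimethoxy-2-(4-methoxyphenyl)-4H-chromen-4-one (apigenin trimethyl ether) | COc1ccc(cc1)-c1cc(=O)c2c(OC)cc(OC)cc2o1 | starting material
3 | 2-{4-hydroxy-3-[5,7-dimethoxy-2-(4-methoxyphenyl)-4-oxo-4H-chromen-8-yl]phenyl}acetic acid | OC(=O)Cc1ccc(O)c(c1)-c1c(OC)cc(OC)c2c(=O)cc(oc12)-c1ccc(OC)cc1 | intermediate
4 | phloroglucinol (benzene-1,3,5-triol) | Oc1cc(O)cc(O)c1 | starting material
5 | 8-{2-hydroxy-5-[2-oxo-2-(2,4,6-trihydroxyphenyl)ethyl]phenyl}-5,7-dimethoxy-2-(4-methoxyphenyl)-4H-chromen-4-one (deoxybenzoin) | O=C(Cc1ccc(O)c(c1)-c1c(OC)cc(OC)c2c(=O)cc(oc12)-c1ccc(OC)cc1)c1c(O)cc(O)cc1O | intermediate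
6 | 8-{5-[1-(dimethylamino)-3-oxo-3-(2,4,6-trihydroxyphenyl)prop-1-en-2-yl]-2-hydroxyphenyl}-5,7-dimethoxy-2-(4-methoxyphenyl)-4H-chromen-4-one (enaminone; transient, alkene geometry not defined) | CN(C)C=C(C(=O)c1c(O)cc(O)cc1O)c1ccc(O)c(c1)-c1c(OC)cc(OC)c2c(=O)cc(oc12)-c1ccc(OC)cc1 | intermediate
7 | 8-[5-(5,7-dihydroxy-4-oxo-4H-chromen-3-yl)-2-hydroxyphenyl]-5,7-dimethoxy-2-(4-methoxyphenyl)-4H-chromen-4-one | O=c1c(-c2ccc(O)c(-c3c(OC)cc(OC)c4c(=O)cc(-c5ccc(OC)cc5)oc34)c2)coc2cc(O)cc(O)c12 | intermediate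
8 | 8-[5-(5,7-dihydroxy-4-oxo-4H-chromen-3-yl)-2-hydroxyphenyl]-5,7-dihydroxy-2-(4-hydroxyphenyl)-4H-chromen-4-one | O=c1c(-c2ccc(O)c(-c3c(O)cc(O)c4c(=O)cc(-c5ccc(O)cc5)oc34)c2)coc2cc(O)cc(O)c12 | target

**Totals**
Total step count: 3. Longest linear sequence: 3 steps (1 and 2 to 3, then 7, then 8).

**Steps most likely to fail, with fallbacks**

Step 1 is the most likely to fail: the cross-coupling may give the C6 isomer, homodimers of the phenol, or no cross-product because the flavone ring A is a weaker nucleophile than the usual polymethoxyarenes. The fallback makes the same bond with fixed regiochemistry by a palladium-catalysed coupling of pre-functionalised partners. It sets out from 2 and 1. Compound 2 is iodinated at C8 (NIS, cat. TFA, MeCN, rt) to 8-iodo-5,7-dimethoxy-2-(4-methoxyphenyl)-4H-chromen-4-one F1. This is borylated (B2pin2, PdCl2(dppf), KOAc, dioxane, 90 °C) to 5,7-dimethoxy-2-(4-methoxyphenyl)-8-(4,4,5,5-tetramethyl-1,3,2-dioxaborolan-2-yl)-4H-chromen-4-one F2. Compound 1 is brominated ortho to its OH (Br2, AcOH, rt) to 2-(3-bromo-4-hydroxyphenyl)acetic acid F3. Suzuki–Miyaura coupling of F2 with F3 (Pd(OAc)2, SPhos, K3PO4, dioxane/H2O, 80 °C; the hindered ligand counters protodeboronation of the di-ortho-oxygenated boronate) comes back to the route at 3.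

Step 2 is the next most likely to fail: acylation by the bulky, Lewis-basic acid 3 in hot BF3·Et2O may be slow or accompanied by acylation or formylation of the flavone unit. The fallback replaces the carboxylic-acid Friedel–Crafts reaction by a low-temperature nitrile (Houben–Hoesch) acylation. It sets out from 2, with bought 2-(4-hydroxyphenyl)acetonitrile F4 taking the place of 1. The coupling of step 1 then gives 2-{4-hydroxy-3-[5,7-dimethoxy-2-(4-methoxyphenyl)-4-oxo-4H-chromen-8-yl]phenyl}acetonitrile F5. Reaction of F5 with 4 (ZnCl2, HCl gas, Et2O/dioxane, 0 °C) precipitates 2-{4-hydroxy-3-[5,7-dimethoxy-2-(4-methoxyphenyl)-4-oxo-4H-chromen-8-yl]phenyl}-1-(2,4,6-trihydroxyphenyl)ethan-1-iminium chloride F6. Hydrolysis (H2O, 100 °C) gives deoxybenzoin 5, here isolated, which is where the fallback comes back to the route; 5 is then closed to 7 by the second stage of step 2 (BF3·Et2O, DMF, MsCl).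

Step 3 is the third: demethylation of the large hexa-oxygenated biflavonoid may stop short (the 7- and 4'-methyl ethers are slow) or give a product that is hard to purify. The fallback moves the deprotection forward to the small acid, which can be purified by base extraction, so that no protecting group is left at the end. It sets out from 3. BBr3 (CH2Cl2, −78 °C to rt) gives 2-{3-[5,7-dihydroxy-2-(4-hydroxyphenyl)-4-oxo-4H-chromen-8-yl]-4-hydroxyphenyl}acetic acid F7. F7 is then annulated with 4 under the conditions of step 2, where free phenols are tolerated. The annulation passes through the deoxybenzoin 8-{2-hydroxy-5-[2-oxo-2-(2,4,6-trihydroxyphenyl)ethyl]phenyl}-5,7-dihydroxy-2-(4-hydroxyphenyl)-4H-chromen-4-one F8 and the enaminone 8-{5-[1-(dimethylamino)-3-oxo-3-(2,4,6-trihydroxyphenyl)prop-1-en-2-yl]-2-hydroxyphenyl}-5,7-dihydroxy-2-(4-hydroxyphenyl)-4H-chromen-4-one F9, and comes back to the route at 8.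

**Further compounds**
F1 | step 1 | 8-iodo-5,7-dimethoxy-2-(4-methoxyphenyl)-4H-chromen-4-one | COc1ccc(cc1)-c1cc(=O)c2c(OC)cc(OC)c(I)c2o1
F2 | step 1 | 5,7-dimethoxy-2-(4-methoxyphenyl)-8-(4,4,5,5-tetramethyl-1,3,2-dioxaborolan-2-yl)-4H-chromen-4-one | COc1ccc(cc1)-c1cc(=O)c2c(OC)cc(OC)c(B3OC(C)(C)C(C)(C)O3)c2o1
F3 | step 1 | 2-(3-bromo-4-hydroxyphenyl)acetic acid | OC(=O)Cc1ccc(O)c(Br)c1
F4 | step 2 | 2-(4-hydroxyphenyl)acetonitrile (bought) | N#CCc1ccc(O)cc1
F5 | step 2 | 2-{4-hydroxy-3-[5,7-dimethoxy-2-(4-methoxyphenyl)-4-oxo-4H-chromen-8-yl]phenyl}acetonitrile | N#CCc1ccc(O)c(c1)-c1c(OC)cc(OC)c2c(=O)cc(oc12)-c1ccc(OC)cc1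
F6 | step 2 | 2-{4-hydroxy-3-[5,7-dimethoxy-2-(4-methoxyphenyl)-4-oxo-4H-chromen-8-yl]phenyl}-1-(2,4,6-trihydroxyphenyl)ethan-1-iminium chloride | [NH2+]=C(Cc1ccc(O)c(c1)-c1c(OC)cc(OC)c2c(=O)cc(oc12)-c1ccc(OC)cc1)c1c(O)cc(O)cc1O.[Cl-]
F7 | step 3 | 2-{3-[5,7-dihydroxy-2-(4-hydroxyphenyl)-4-oxo-4H-chromen-8-yl]-4-hydroxyphenyl}acetic acid | OC(=O)Cc1ccc(O)c(c1)-c1c(O)cc(O)c2c(=O)cc(oc12)-c1ccc(O)cc1
F8 | step 3 | 8-{2-hydroxy-5-[2-oxo-2-(2,4,6-trihydroxyphenyl)ethyl]phenyl}-5,7-dihydroxy-2-(4-hydroxyphenyl)-4H-chromen-4-one | O=C(Cc1ccc(O)c(c1)-c1c(O)cc(O)c2c(=O)cc(oc12)-c1ccc(O)cc1)c1c(O)cc(O)cc1O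
F9 | step 3 | 8-{5-[1-(dimethylamino)-3-oxo-3-(2,4,6-trihydroxyphenyl)prop-1-en-2-yl]-2-hydroxyphenyl}-5,7-dihydroxy-2-(4-hydroxyphenyl)-4H-chromen-4-one (alkene geometry not defined) | CN(C)C=C(C(=O)c1c(O)cc(O)cc1O)c1ccc(O)c(c1)-c1c(O)cc(O)c2c(=O)cc(oc12)-c1ccc(O)cc1
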